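**Plan**

- Retrosynthesis: the twelve phenols are masked as benzyl ethers. The first cut is the C4–C8 bond between the upper 3-deoxyflavan unit and C8 of the lower epigallocatechin gallate unit (flavan-4-yl cation plus arene), the second the gallate ester, the third and strategic one the pair C2–C3 and O1–C8a in ring C of the upper unit.
- Enabling feature: in the ring A precursor, C8a carries fluorine ortho to the C4 carbonyl and meta to both benzyloxy groups, and C3 is the terminus of an enol silane. The ring B aldehyde C2=O1 can therefore be inserted between C3 and C8a by aldol addition and ipso substitution; Si and F leave together as Me3SiF, and the C4 carbonyl is later reduced and ionised.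
- Forward order: ring A ketone (steps 1–3), ring C closed onto ring A with ring B attached (step 4), reduction (step 5), lower unit from epigallocatechin (steps 6–7), union at C4 (step 8), hydrogenolysis (step 9).
- Stereochemistry: C2 (S) by catalyst control in step 4; C4 (R, trans to the 2-aryl group) by substrate control in step 8; C2 and C3 of the lower unit (R,R) from natural (−)-epigallocatechin.

Key step: step 4

Assumption: 5-fluororesorcinol, 3,4-bis(benzyloxy)benzaldehyde, (−)-epigallocatechin and 3,4,5-tris(benzyloxy)benzoic acid are bought; the upper flavan unit is numbered O1, C2, C3, C4, C4a, C5–C8, C8a, and positions of the other flavan are called "of the lower unit".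

**Route**

Step 1
Reactants: 1 5-fluororesorcinol
Product: 3 1-(2-fluoro-4,6-dihydroxyphenyl)ethanone, via ketiminium chloride 2 (not isolated)
Conditions: MeCN, ZnCl2, HCl (g), Et2O, 0 °C to rt; then H2O, 100 °C
Reagents that add atoms: acetonitrile CC#N; water O
Why: Hoesch acylation, in which the nitrilium electrophile should attack the ring carbon ortho to one hydroxyl, para to the other and next to the small fluorine (the two such positions are equivalent), and the ketiminium salt is hydrolysed to the methyl ketone; no stereocentre is formed.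

Step 2
Reactants: 3 1-(2-fluoro-4,6-dihydroxyphenyl)ethanone
Product: 4 1-[2,4-bis(benzyloxy)-6-fluorophenyl]ethanone
Conditions: BnBr, K2CO3, DMF, 60 °C
Reagents that add atoms: benzyl bromide BrCc1ccccc1
Why: Williamson ether synthesis on both phenoxides (the hydrogen-bonded ortho hydroxyl needs the warm DMF), while the aryl fluoride should survive because phenoxide and carbonate are too weak as nucleophiles for SNAr here.

Step 3
Reactants: 4 1-[2,4-bis(benzyloxy)-6-fluorophenyl]ethanone
Product: 5 {[1-(2,4-bis(benzyloxy)-6-fluorophenyl)ethenyl]oxy}trimethylsilane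
Conditions: Me3SiOTf, Et3N, CH2Cl2, 0 °C
Reagents that add atoms: trimethylsilyl trifluoromethanesulfonate C[Si](C)(C)OS(=O)(=O)C(F)(F)F
Why: Soft enolisation and O-silylation of the only enolisable position (the acetyl CH3, the future C3) gives the enol silane without touching the C–F bond.

Step 4
Reactants: 5 {[1-(2,4-bis(benzyloxy)-6-fluorophenyl)ethenyl]oxy}trimethylsilane; 6 3,4-bis(benzyloxy)benzaldehyde (1.2 equiv)
Product: 9 (2S)-5,7-bis(benzyloxy)-2-[3,4-bis(benzyloxy)phenyl]-2,3-dihydro-4H-chromen-4-one, via silyl aldol ether 7 (not isolated), via alkoxide 8 (not isolated)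
Conditions: (R)-2-butyl-4-(1H-indol-3-ylmethyl)-3-(4-methylbenzenesulfonyl)-1,3,2-oxazaborolidin-5-one (20 mol %), EtCN, −78 °C; then Bu4N[Ph3SiF2] (40 mol %), DMF, −40 to 20 °C
Reagents that add atoms: none
Why: Proposed new method: stage one is a chiral-Lewis-acid Mukaiyama aldol addition in which C3 of enol silane 5 attacks the boron-bound aldehyde carbon C2 and the silyl group moves to the aldolate oxygen (closest known type: oxazaborolidinone-catalysed additions of methyl-ketone enol silanes to aromatic aldehydes), and stage two is a fluoride-relay intramolecular SNAr in which fluoride frees alkoxide 8, O1 adds to C8a and the fluoride expelled from C8a desilylates the next molecule of 7 (closest known types: fluoride-catalysed aryl ether formation from silyl ethers and activated aryl fluorides with loss of Me3SiF, and base-induced ring closure of 2-fluoroaryl 1,3-diketones to chromones). Ring C is closed by addition–elimination at the arene carbon C8a, a 6-endo-trig closure with respect to the C4a=C8a bond through which the negative charge passes to the C4 carbonyl; it is possible because C8a–F is ortho to that carbonyl and meta to both benzyloxy groups, which therefore do not deactivate it by resonance. The only new stereocentre, C2, is set in the aldol stage by catalyst control: the indolylmethyl arm of the (R)-tryptophan-derived catalyst should shield the Re face of the coordinated aldehyde so that addition to the Si face gives the S configuration (the antipodal catalyst is used if a model aldehyde shows the opposite sense), and the C2–O1 bond is not broken afterwards. The step needs ring closure to be faster than retro-aldol cleavage, E1cB loss of the silyloxy group to the chalcone and base-induced opening of the flavanone, which the substoichiometric fluoride, the absence of any stoichiometric base and the six-membered transition state onto an activated C–F bond should secure. The slight excess of aldehyde leaves no enol silane to be turned by fluoride into a basic enolate.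

Step 5
Reactants: 9 (2S)-5,7-bis(benzyloxy)-2-[3,4-bis(benzyloxy)phenyl]-2,3-dihydro-4H-chromen-4-one
Product: 10 (2S,4S)-5,7-bis(benzyloxy)-2-[3,4-bis(benzyloxy)phenyl]chroman-4-ol (2,4-cis)
Conditions: NaBH4, CeCl3·7H2O, MeOH/THF, −20 °C
Reagents that add atoms: none
Why: Luche-type 1,2-reduction with axial hydride delivery should give mainly the 2,4-cis alcohol, and the buffered cold medium should avoid base-induced opening of ring C so that C2 is kept (the C4 configuration is lost again in step 8).

Step 6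
Reactants: 11 (−)-epigallocatechin
Product: 12 (2R,3R)-5,7-bis(benzyloxy)-2-[3,4,5-tris(benzyloxy)phenyl]chroman-3-ol
Conditions: BnBr, K2CO3, DMF, 0 °C to rt, argon
Reagents that add atoms: benzyl bromide BrCc1ccccc1
Why: Williamson benzylation of the five phenols, in which the secondary 3-OH is not deprotonated by carbonate and stays free, and the mild oxygen-free conditions should leave both stereocentres untouched.

Step 7
Reactants: 12 (2R,3R)-5,7-bis(benzyloxy)-2-[3,4,5-tris(benzyloxy)phenyl]chroman-3-ol; 13 3,4,5-tris(benzyloxy)benzoic acid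
Product: 14 (2R,3R)-5,7-bis(benzyloxy)-2-[3,4,5-tris(benzyloxy)phenyl]chroman-3-yl 3,4,5-tris(benzyloxy)benzoate
Conditions: DCC, DMAP, CH2Cl2, rt
Reagents that add atoms: none
Why: Steglich esterification of the axial 3-OH through the acylpyridinium species; the C3–O bond is not broken, so the configuration is retained.

Step 8
Reactants: 10 (2S,4S)-5,7-bis(benzyloxy)-2-[3,4-bis(benzyloxy)phenyl]chroman-4-ol; 14 (2R,3R)-5,7-bis(benzyloxy)-2-[3,4,5-tris(benzyloxy)phenyl]chroman-3-yl 3,4,5-tris(benzyloxy)benzoate (3 equiv)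
Product: 16 (2R,3R)-5,7-bis(benzyloxy)-8-{(2S,4R)-5,7-bis(benzyloxy)-2-[3,4-bis(benzyloxy)phenyl]chroman-4-yl}-2-[3,4,5-tris(benzyloxy)phenyl]chroman-3-yl 3,4,5-tris(benzyloxy)benzoate, via flavan-4-yl cation 15 (not isolated)
Conditions: Me3SiOTf (20 mol %), 4 Å molecular sieves, CH2Cl2, −78 to −40 °C
Reagents that add atoms: none
Why: Lewis-acid-promoted dehydrative Friedel–Crafts alkylation as used for proanthocyanidins: the benzylic 4-hydroxyl of 10 is silylated and leaves (overall as water, bound by the sieves) to give cation 15 stabilised by the 5- and 7-oxygens, C8 of the lower unit (between O1 and 7-OBn, less hindered than C6 between two OBn groups) attacks, and pseudo-axial attack on the half-chair cation on the face away from the equatorial 2-aryl group, reinforced by the peri 5-OBn group that disfavours an equatorial C4 substituent, should give the 2,4-trans (4R) isomer, while excess 14 suppresses self-condensation.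

Step 9
Reactants: 16 (2R,3R)-5,7-bis(benzyloxy)-8-{(2S,4R)-5,7-bis(benzyloxy)-2-[3,4-bis(benzyloxy)phenyl]chroman-4-yl}-2-[3,4,5-tris(benzyloxy)phenyl]chroman-3-yl 3,4,5-tris(benzyloxy)benzoate
Product: 17 (2R,3R)-8-[(2S,4R)-2-(3,4-dihydroxyphenyl)-5,7-dihydroxychroman-4-yl]-5,7-dihydroxy-2-(3,4,5-trihydroxyphenyl)chroman-3-yl 3,4,5-trihydroxybenzoate
Conditions: H2 (1 atm), Pd(OH)2/C, THF/MeOH, rt
Reagents that add atoms: none
Why: Hydrogenolysis of the twelve benzyl ethers under neutral conditions, which the gallate ester, the two cyclic benzylic ethers and the C4–C8 bond are expected to survive as in procyanidin gallate work, so no stereocentre is touched.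

**Compound list**

1 | 5-fluororesorcinol | Oc1cc(O)cc(F)c1 | starting material
2 | 1-(2-fluoro-4,6-dihydroxyphenyl)ethan-1-iminium chloride | CC(=[NH2+])c1c(O)cc(O)cc1F.[Cl-] | intermediate
3 | 1-(2-fluoro-4,6-dihydroxyphenyl)ethanone | CC(=O)c1c(O)cc(O)cc1F | intermediate
4 | 1-[2,4-bis(benzyloxy)-6-fluorophenyl]ethanone | CC(=O)c1c(OCc2ccccc2)cc(OCc2ccccc2)cc1F | intermediate
5 | {[1-(2,4-bis(benzyloxy)-6-fluorophenyl)ethenyl]oxy}trimethylsilane | C=C(O[Si](C)(C)C)c1c(OCc2ccccc2)cc(OCc2ccccc2)cc1F | intermediate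
6 | 3,4-bis(benzyloxy)benzaldehyde | O=Cc1ccc(OCc2ccccc2)c(OCc2ccccc2)c1 | starting material
7 | (3S)-1-[2,4-bis(benzyloxy)-6-fluorophenyl]-3-[3,4-bis(benzyloxy)phenyl]-3-(trimethylsilyloxy)propan-1-one | C[Si](C)(C)O[C@@H](CC(=O)c1c(OCc2ccccc2)cc(OCc2ccccc2)cc1F)c1ccc(OCc2ccccc2)c(OCc2ccccc2)c1 | intermediate
8 | (1S)-3-[2,4-bis(benzyloxy)-6-fluorophenyl]-1-[3,4-bis(benzyloxy)phenyl]-3-oxopropan-1-olate | [O-][C@@H](CC(=O)c1c(OCc2ccccc2)cc(OCc2ccccc2)cc1F)c1ccc(OCc2ccccc2)c(OCc2ccccc2)c1 | intermediate
9 | (2S)-5,7-bis(benzyloxy)-2-[3,4-bis(benzyloxy)phenyl]-2,3-dihydro-4H-chromen-4-one | O=C1C[C@@H](c2ccc(OCc3ccccc3)c(OCc3ccccc3)c2)Oc2cc(OCc3ccccc3)cc(OCc3ccccc3)c21 | intermediate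
10 | (2S,4S)-5,7-bis(benzyloxy)-2-[3,4-bis(benzyloxy)phenyl]chroman-4-ol | O[C@H]1C[C@@H](c2ccc(OCc3ccccc3)c(OCc3ccccc3)c2)Oc2cc(OCc3ccccc3)cc(OCc3ccccc3)c21 | intermediate
11 | (−)-epigallocatechin, (2R,3R) | O[C@@H]1Cc2c(O)cc(O)cc2O[C@@H]1c1cc(O)c(O)c(O)c1 | starting material
12 | (2R,3R)-5,7-bis(benzyloxy)-2-[3,4,5-tris(benzyloxy)phenyl]chroman-3-ol | O[C@@H]1Cc2c(OCc3ccccc3)cc(OCc3ccccc3)cc2O[C@@H]1c1cc(OCc2ccccc2)c(OCc2ccccc2)c(OCc2ccccc2)c1 | intermediate
13 | 3,4,5-tris(benzyloxy)benzoic acid | OC(=O)c1cc(OCc2ccccc2)c(OCc2ccccc2)c(OCc2ccccc2)c1 | starting material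
14 | (2R,3R)-5,7-bis(benzyloxy)-2-[3,4,5-tris(benzyloxy)phenyl]chroman-3-yl 3,4,5-tris(benzyloxy)benzoate | O=C(O[C@@H]1Cc2c(OCc3ccccc3)cc(OCc3ccccc3)cc2O[C@@H]1c1cc(OCc2ccccc2)c(OCc2ccccc2)c(OCc2ccccc2)c1)c1cc(OCc2ccccc2)c(OCc2ccccc2)c(OCc2ccccc2)c1 | intermediate
15 | (2S)-5,7-bis(benzyloxy)-2-[3,4-bis(benzyloxy)phenyl]chroman-4-ylium | [CH+]1C[C@@H](c2ccc(OCc3ccccc3)c(OCc3ccccc3)c2)Oc2cc(OCc3ccccc3)cc(OCc3ccccc3)c21 | intermediate
16 | (2R,3R)-5,7-bis(benzyloxy)-8-{(2S,4R)-5,7-bis(benzyloxy)-2-[3,4-bis(benzyloxy)phenyl]chroman-4-yl}-2-[3,4,5-tris(benzyloxy)phenyl]chroman-3-yl 3,4,5-tris(benzyloxy)benzoate | O=C(O[C@@H]1Cc2c(OCc3ccccc3)cc(OCc3ccccc3)c([C@@H]3C[C@@H](c4ccc(OCc5ccccc5)c(OCc5ccccc5)c4)Oc4cc(OCc5ccccc5)cc(OCc5ccccc5)c43)c2O[C@@H]1c1cc(OCc2ccccc2)c(OCc2ccccc2)c(OCc2ccccc2)c1)c1cc(OCc2ccccc2)c(OCc2ccccc2)c(OCc2ccccc2)c1 | intermediate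
17 | (2R,3R)-8-[(2S,4R)-2-(3,4-dihydroxyphenyl)-5,7-dihydroxychroman-4-yl]-5,7-dihydroxy-2-(3,4,5-trihydroxyphenyl)chroman-3-yl 3,4,5-trihydroxybenzoate | O=C(O[C@@H]1Cc2c(O)cc(O)c([C@@H]3C[C@@H](c4ccc(O)c(O)c4)Oc4cc(O)cc(O)c43)c2O[C@@H]1c1cc(O)c(O)c(O)c1)c1cc(O)c(O)c(O)c1 | target

**Step count and risks**

Total steps: 9. Longest linear sequence: 7 (steps 1, 2, 3, 4, 5, 8, 9).

Steps most likely to fail:

1. Step 4 (proposed new method). What may go wrong: retro-aldol cleavage or E1cB loss of the silyloxy group once fluoride frees the alkoxide; insufficient face selectivity with the hindered, twisted enol silane; or erosion of the C2 configuration by reversible opening of ring C. The fallback uses known chemistry, sets out from 4 and returns at 10. Ketone 4 is deprotonated with LiN(SiMe3)2 (2 equiv) in THF at −78 °C and C-acylated with 3,4-bis(benzyloxy)benzoyl chloride F1 (from the commercial acid and oxalyl chloride). This gives the lithium enolate of 1-[2,4-bis(benzyloxy)-6-fluorophenyl]-3-[3,4-bis(benzyloxy)phenyl]propane-1,3-dione F2, which on warming in THF/DMF should close by intramolecular SNAr of the enolate oxygen onto C8a–F to 5,7-bis(benzyloxy)-2-[3,4-bis(benzyloxy)phenyl]-4H-chromen-4-one F3. This one-flask Claisen acylation and SNAr still forms C2–C3 and O1–C8a together. Asymmetric hydrogenation of F3 with Ru(η4-1,5-cyclooctadiene)(η3-2-methylallyl)2, 1,3-bis[(R)-1-(naphthalen-1-yl)ethyl]-4,5-dihydroimidazolium tetrafluoroborate (or its antipode, whichever gives the 2S series on a model flavone), KOtBu and H2 under pressure should reduce C2=C3 and C4=O from one face and give 10 directly. Any 9 left over is reduced as in step 5.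

2. Step 8. What may go wrong: attack through C6 of the lower unit, attack on the wrong face of C4, or capture of the cation by ring A of 10 or 16 (oligomerisation). The fallback sets out from 12 and returns at 16. NBS (CH2Cl2, −78 °C) should brominate 12 at C8 to give (2R,3R)-5,7-bis(benzyloxy)-8-bromo-2-[3,4,5-tris(benzyloxy)phenyl]chroman-3-ol F4. t-BuLi (3 equiv, THF, −78 °C; alkoxide formation and Br–Li exchange), B(OiPr)3 and aqueous KHF2 then give potassium [(2R,3R)-5,7-bis(benzyloxy)-3-hydroxy-2-(3,4,5-tris(benzyloxy)phenyl)chroman-8-yl]trifluoroborate F5. BF3·OEt2 ionises 10, and the cation is taken up by ipso substitution of the C–B bond, the hydroxyl of 10 ending on boron as K[BF3(OH)]. This fixes the position of attack and makes the nucleophile more reactive than ring A of any flavan present. The product is (2R,3R)-5,7-bis(benzyloxy)-8-{(2S,4R)-5,7-bis(benzyloxy)-2-[3,4-bis(benzyloxy)phenyl]chroman-4-yl}-2-[3,4,5-tris(benzyloxy)phenyl]chroman-3-ol F6. Esterification of its 3-OH with 13 (DCC, DMAP, CH2Cl2) gives 16.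

3. Step 6. What may go wrong: air oxidation of the pyrogallol ring as its phenoxide, C-benzylation of ring A and base-induced epimerisation at C2 during the slow fivefold alkylation. The fallback sets out from 11 and returns at 12. 11 is peracetylated (Ac2O, pyridine) to the air-stable (2R,3R)-2-(3,4,5-triacetoxyphenyl)chroman-3,5,7-triyl triacetate F7. The five aryl acetates are exchanged for benzyl ethers in one flask (BnBr, K2CO3, KI, acetone with a little water, reflux), so that each phenoxide is released slowly and alkylated at once. This gives (2R,3R)-5,7-bis(benzyloxy)-2-[3,4,5-tris(benzyloxy)phenyl]chroman-3-yl acetate F8. K2CO3/MeOH removes the remaining alkyl acetate to give 12.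

**Further compounds**

F1 | step 4 | 3,4-bis(benzyloxy)benzoyl chloride | O=C(Cl)c1ccc(OCc2ccccc2)c(OCc2ccccc2)c1
F2 | step 4 | 1-[2,4-bis(benzyloxy)-6-fluorophenyl]-3-[3,4-bis(benzyloxy)phenyl]propane-1,3-dione | O=C(CC(=O)c1c(OCc2ccccc2)cc(OCc2ccccc2)cc1F)c1ccc(OCc2ccccc2)c(OCc2ccccc2)c1
F3 | step 4 | 5,7-bis(benzyloxy)-2-[3,4-bis(benzyloxy)phenyl]-4H-chromen-4-one | O=c1cc(-c2ccc(OCc3ccccc3)c(OCc3ccccc3)c2)oc2cc(OCc3ccccc3)cc(OCc3ccccc3)c12
F4 | step 8 | (2R,3R)-5,7-bis(benzyloxy)-8-bromo-2-[3,4,5-tris(benzyloxy)phenyl]chroman-3-ol | O[C@@H]1Cc2c(OCc3ccccc3)cc(OCc3ccccc3)c(Br)c2O[C@@H]1c1cc(OCc2ccccc2)c(OCc2ccccc2)c(OCc2ccccc2)c1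
F5 | step 8 | potassium [(2R,3R)-5,7-bis(benzyloxy)-3-hydroxy-2-(3,4,5-tris(benzyloxy)phenyl)chroman-8-yl]trifluoroborate | [K+].O[C@@H]1Cc2c(OCc3ccccc3)cc(OCc3ccccc3)c([B-](F)(F)F)c2O[C@@H]1c1cc(OCc2ccccc2)c(OCc2ccccc2)c(OCc2ccccc2)c1
F6 | step 8 | (2R,3R)-5,7-bis(benzyloxy)-8-{(2S,4R)-5,7-bis(benzyloxy)-2-[3,4-bis(benzyloxy)phenyl]chroman-4-yl}-2-[3,4,5-tris(benzyloxy)phenyl]chroman-3-ol | O[C@@H]1Cc2c(OCc3ccccc3)cc(OCc3ccccc3)c([C@@H]3C[C@@H](c4ccc(OCc5ccccc5)c(OCc5ccccc5)c4)Oc4cc(OCc5ccccc5)cc(OCc5ccccc5)c43)c2O[C@@H]1c1cc(OCc2ccccc2)c(OCc2ccccc2)c(OCc2ccccc2)c1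
F7 | step 6 | (2R,3R)-2-(3,4,5-triacetoxyphenyl)chroman-3,5,7-triyl triacetate | CC(=O)O[C@@H]1Cc2c(OC(C)=O)cc(OC(C)=O)cc2O[C@@H]1c1cc(OC(C)=O)c(OC(C)=O)c(OC(C)=O)c1
F8 | step 6 | (2R,3R)-5,7-bis(benzyloxy)-2-[3,4,5-tris(benzyloxy)phenyl]chroman-3-yl acetate | CC(=O)O[C@@H]1Cc2c(OCc3ccccc3)cc(OCc3ccccc3)cc2O[C@@H]1c1cc(OCc2ccccc2)c(OCc2ccccc2)c(OCc2ccccc2)c1
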